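## Retrosynthetic overview

1. The target comes from global hydrogenolysis of its penta-O-benzyl ether; the two methyl ethers are kept.
2. The pyranone ring of the dimethoxyaryl flavone (unit B) comes from I2/DMSO oxidative cyclisation of a 2'-hydroxychalcone. That chalcone is made by an intermolecular Claisen–Schmidt aldol between a flavone-bearing biaryl aldehyde and 2-hydroxy-4,6-bis(benzyloxy)acetophenone (the fragment union).
3. The 3'–8'' biaryl bond comes from Suzuki coupling of tri-O-benzyl-8-iodoapigenin with the pinacol boronate of 3-bromo-4,5-dimethoxybenzaldehyde.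
4. The 8-iodoapigenin unit (unit A) comes from an earlier Claisen–Schmidt aldol and I2/DMSO cyclisation of the 3-iodoacetophenone with 4-(benzyloxy)benzaldehyde; both acetophenones derive from 2,4,6-trihydroxyacetophenone.
5. Ring order: pyranone of unit A, then the biaryl bond, then pyranone of unit B.

Assumption: the target SMILES has no stereocentre and no specified axial configuration, so there is no stereochemistry to control; the biaryl axis is formed without stereocontrol.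

## Route

Step 1
Reactants: 1 2,4,6-trihydroxyacetophenone
Product: 2 1-[2,4-bis(benzyloxy)-6-hydroxyphenyl]ethan-1-one
Conditions: BnBr (2.1 equiv), K2CO3 (2.2 equiv), DMF, 0 °C to rt, 16 h
Reagents that add atoms: benzyl bromide, BrCc1ccccc1
Why: Williamson O-alkylation; the 4-OH and one ortho-OH are benzylated, while the second ortho-OH is deactivated by its hydrogen bond to the acetyl C=O and stays free with about two equivalents of BnBr.

Step 2
Reactants: 2 1-[2,4-bis(benzyloxy)-6-hydroxyphenyl]ethan-1-one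
Product: 3 1-[4,6-bis(benzyloxy)-2-hydroxy-3-iodophenyl]ethan-1-one
Conditions: N-iodosuccinimide (1.05 equiv), CF3CO2H (cat.), MeCN/CH2Cl2, 0 °C to rt
Reagents that add atoms: N-iodosuccinimide, O=C1CCC(=O)N1I
Why: Electrophilic aromatic iodination ortho to the free chelated phenol (C3), the position at which 2-hydroxy-4,6-dialkoxyacetophenones are halogenated, so iodine sits on the carbon that becomes C8 of the flavone.

Step 3
Reactants: 3 1-[4,6-bis(benzyloxy)-2-hydroxy-3-iodophenyl]ethan-1-one; 4 4-(benzyloxy)benzaldehyde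
Product: 6 (E)-1-[4,6-bis(benzyloxy)-2-hydroxy-3-iodophenyl]-3-[4-(benzyloxy)phenyl]prop-2-en-1-one (iodochalcone), via racemic β-hydroxy ketone aldol adduct 5 (not isolated)
Conditions: KOH (50% aq., excess), EtOH/THF, rt, 24–48 h; then 1 M HCl
Reagents that add atoms: none
Why: Claisen–Schmidt crossed aldol condensation; the methyl ketone enolate adds to the non-enolisable aldehyde and aldol 5 dehydrates by E1cB to the thermodynamically favoured E-enone, leaving no stereocentre.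

Step 4
Reactants: 6 iodochalcone
Product: 8 tri-O-benzyl-8-iodoapigenin [5,7-bis(benzyloxy)-2-[4-(benzyloxy)phenyl]-8-iodo-4H-chromen-4-one], via racemic 8-iodoflavanone 7 (not isolated)
Conditions: I2 (10 mol %), DMSO, 130 °C, 2–4 h; aq. Na2S2O3 work-up
Reagents that add atoms: none
Why: Iodine/DMSO oxidative cyclisation of a 2'-hydroxychalcone; oxa-Michael closure through the only free phenol (next to the C–I carbon) gives flavanone 7, which iodine dehydrogenates to the flavone while DMSO reoxidises HI, fixing iodine at C8.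

Step 5
Reactants: 9 3-bromo-4,5-dimethoxybenzaldehyde
Product: 10 3,4-dimethoxy-5-(4,4,5,5-tetramethyl-1,3,2-dioxaborolan-2-yl)benzaldehyde
Conditions: B2pin2 (1.2 equiv), PdCl2(dppf) (3 mol %), KOAc (3 equiv), 1,4-dioxane, 90 °C; filtration through Celite
Reagents that add atoms: bis(pinacolato)diboron, CC1(C)OB(OC1(C)C)B1OC(C)(C)C(C)(C)O1
Why: Miyaura borylation of an aryl bromide tolerates the free aldehyde, and KOAc is too weak a base to promote Suzuki homocoupling.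

Step 6
Reactants: 8 tri-O-benzyl-8-iodoapigenin; 10 3,4-dimethoxy-5-(pinacolboryl)benzaldehyde (1.5 equiv)
Product: 11 3-{5,7-bis(benzyloxy)-2-[4-(benzyloxy)phenyl]-4-oxo-4H-chromen-8-yl}-4,5-dimethoxybenzaldehyde
Conditions: Pd(OAc)2 (5 mol %), SPhos (10 mol %), K3PO4 (3 equiv), toluene/H2O 10:1, 100 °C
Reagents that add atoms: none
Why: Suzuki–Miyaura cross-coupling; the bulky electron-rich SPhos ligand suits the di-ortho-substituted iodide and the ortho-methoxy boronate, and the new axis is not a defined stereoelement of the target.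

Step 7
Reactants: 11 flavone biaryl aldehyde; 2 1-[2,4-bis(benzyloxy)-6-hydroxyphenyl]ethan-1-one (1.3 equiv)
Product: 13 (E)-1-[2,4-bis(benzyloxy)-6-hydroxyphenyl]-3-(3-{5,7-bis(benzyloxy)-2-[4-(benzyloxy)phenyl]-4-oxo-4H-chromen-8-yl}-4,5-dimethoxyphenyl)prop-2-en-1-one (flavone–chalcone), via racemic aldol adduct 12 (not isolated)
Conditions: KOH (50% aq., excess), EtOH/THF 1:1, rt, 24–48 h; then 1 M HCl
Reagents that add atoms: none
Why: Claisen–Schmidt aldol condensation joining the two large fragments; the enolate of 2 adds to the non-enolisable aryl aldehyde of 11 and E1cB dehydration of 12 gives the E-chalcone, the fully O-alkylated flavone being stable to hydroxide at room temperature.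

Step 8
Reactants: 13 flavone–chalcone
Product: 15 penta-O-benzyl-5'-methoxybilobetin [8-{5-[5,7-bis(benzyloxy)-4-oxo-4H-chromen-2-yl]-2,3-dimethoxyphenyl}-5,7-bis(benzyloxy)-2-[4-(benzyloxy)phenyl]-4H-chromen-4-one], via racemic flavanone 14 (not isolated)
Conditions: I2 (10–20 mol %), DMSO, 130 °C, 3–5 h; aq. Na2S2O3 work-up
Reagents that add atoms: none
Why: Iodine/DMSO oxidative cyclisation of the 2'-hydroxychalcone (oxa-Michael closure to flavanone 14, then iodine-mediated dehydrogenation with DMSO as terminal oxidant) builds the second pyranone; benzyl and methyl ethers and the first flavone are inert.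

Step 9
Reactants: 15 penta-O-benzyl-5'-methoxybilobetin
Product: 16 5'-methoxybilobetin [8-[5-(5,7-dihydroxy-4-oxo-4H-chromen-2-yl)-2,3-dimethoxyphenyl]-5,7-dihydroxy-2-(4-hydroxyphenyl)-4H-chromen-4-one]
Conditions: H2 (1 atm), Pd/C (10 wt %), THF/MeOH 1:1, rt
Reagents that add atoms: none
Why: Catalytic hydrogenolysis cleaves the five benzyl aryl ethers and leaves the aryl methyl ethers and the vinylogous-ester C2=C3 bonds of both chromones untouched; there is no stereocentre to preserve.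

## Compound list

1 | 2,4,6-trihydroxyacetophenone | CC(=O)c1c(O)cc(O)cc1O | starting material
2 | 1-[2,4-bis(benzyloxy)-6-hydroxyphenyl]ethan-1-one | CC(=O)c1c(O)cc(OCc2ccccc2)cc1OCc1ccccc1 | intermediate
3 | 1-[4,6-bis(benzyloxy)-2-hydroxy-3-iodophenyl]ethan-1-one | CC(=O)c1c(O)c(I)c(OCc2ccccc2)cc1OCc1ccccc1 | intermediate
4 | 4-(benzyloxy)benzaldehyde | O=Cc1ccc(OCc2ccccc2)cc1 | starting material
5 | racemic 1-[4,6-bis(benzyloxy)-2-hydroxy-3-iodophenyl]-3-[4-(benzyloxy)phenyl]-3-hydroxypropan-1-one (aldol adduct) | O=C(CC(O)c1ccc(OCc2ccccc2)cc1)c1c(O)c(I)c(OCc2ccccc2)cc1OCc1ccccc1 | intermediate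
6 | (E)-1-[4,6-bis(benzyloxy)-2-hydroxy-3-iodophenyl]-3-[4-(benzyloxy)phenyl]prop-2-en-1-one | O=C(/C=C/c1ccc(OCc2ccccc2)cc1)c1c(O)c(I)c(OCc2ccccc2)cc1OCc1ccccc1 | intermediate
7 | racemic 5,7-bis(benzyloxy)-2-[4-(benzyloxy)phenyl]-8-iodochroman-4-one | O=C1CC(c2ccc(OCc3ccccc3)cc2)Oc2c(I)c(OCc3ccccc3)cc(OCc3ccccc3)c21 | intermediate
8 | 5,7-bis(benzyloxy)-2-[4-(benzyloxy)phenyl]-8-iodo-4H-chromen-4-one | O=c1cc(-c2ccc(OCc3ccccc3)cc2)oc2c(I)c(OCc3ccccc3)cc(OCc3ccccc3)c12 | intermediate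
9 | 3-bromo-4,5-dimethoxybenzaldehyde | COc1cc(C=O)cc(Br)c1OC | starting material
10 | 3,4-dimethoxy-5-(4,4,5,5-tetramethyl-1,3,2-dioxaborolan-2-yl)benzaldehyde | COc1cc(C=O)cc(B2OC(C)(C)C(C)(C)O2)c1OC | intermediate
11 | 3-{5,7-bis(benzyloxy)-2-[4-(benzyloxy)phenyl]-4-oxo-4H-chromen-8-yl}-4,5-dimethoxybenzaldehyde | COc1cc(C=O)cc(-c2c(OCc3ccccc3)cc(OCc3ccccc3)c3c(=O)cc(-c4ccc(OCc5ccccc5)cc4)oc23)c1OC | intermediate
12 | racemic 1-[2,4-bis(benzyloxy)-6-hydroxyphenyl]-3-(3-{5,7-bis(benzyloxy)-2-[4-(benzyloxy)phenyl]-4-oxo-4H-chromen-8-yl}-4,5-dimethoxyphenyl)-3-hydroxypropan-1-one (aldol adduct) | COc1cc(C(O)CC(=O)c2c(O)cc(OCc3ccccc3)cc2OCc2ccccc2)cc(-c2c(OCc3ccccc3)cc(OCc3ccccc3)c3c(=O)cc(-c4ccc(OCc5ccccc5)cc4)oc23)c1OC | intermediate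
13 | (E)-1-[2,4-bis(benzyloxy)-6-hydroxyphenyl]-3-(3-{5,7-bis(benzyloxy)-2-[4-(benzyloxy)phenyl]-4-oxo-4H-chromen-8-yl}-4,5-dimethoxyphenyl)prop-2-en-1-one | COc1cc(/C=C/C(=O)c2c(O)cc(OCc3ccccc3)cc2OCc2ccccc2)cc(-c2c(OCc3ccccc3)cc(OCc3ccccc3)c3c(=O)cc(-c4ccc(OCc5ccccc5)cc4)oc23)c1OC | intermediate
14 | racemic 8-{5-[5,7-bis(benzyloxy)-4-oxochroman-2-yl]-2,3-dimethoxyphenyl}-5,7-bis(benzyloxy)-2-[4-(benzyloxy)phenyl]-4H-chromen-4-one | COc1cc(C2CC(=O)c3c(OCc4ccccc4)cc(OCc4ccccc4)cc3O2)cc(-c2c(OCc3ccccc3)cc(OCc3ccccc3)c3c(=O)cc(-c4ccc(OCc5ccccc5)cc4)oc23)c1OC | intermediate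
15 | 8-{5-[5,7-bis(benzyloxy)-4-oxo-4H-chromen-2-yl]-2,3-dimethoxyphenyl}-5,7-bis(benzyloxy)-2-[4-(benzyloxy)phenyl]-4H-chromen-4-one | COc1cc(-c2cc(=O)c3c(OCc4ccccc4)cc(OCc4ccccc4)cc3o2)cc(-c2c(OCc3ccccc3)cc(OCc3ccccc3)c3c(=O)cc(-c4ccc(OCc5ccccc5)cc4)oc23)c1OC | intermediate
16 | 5'-methoxybilobetin, 8-[5-(5,7-dihydroxy-4-oxo-4H-chromen-2-yl)-2,3-dimethoxyphenyl]-5,7-dihydroxy-2-(4-hydroxyphenyl)-4H-chromen-4-one | COc1cc(-c2cc(=O)c3c(O)cc(O)cc3o2)cc(-c2c(O)cc(O)c3c(=O)cc(-c4ccc(O)cc4)oc23)c1OC | target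

## Summary

Total step count: 9.
Longest linear sequence: 8 steps (steps 1, 2, 3, 4, 6, 7, 8, 9; step 5 is a one-step side branch).

Steps most likely to fail, each with a fallback:

- Step 2 (iodination at C5 instead of C3, or di-iodination). The fallback postpones iodination until the flavone exists and sets out from 2. Claisen–Schmidt condensation of 2 with 4 (KOH, EtOH/THF, rt) gives the iodine-free chalcone (E)-1-[2,4-bis(benzyloxy)-6-hydroxyphenyl]-3-[4-(benzyloxy)phenyl]prop-2-en-1-one F1. I2 (cat.)/DMSO at 130 °C closes it to 5,7-bis(benzyloxy)-2-[4-(benzyloxy)phenyl]-4H-chromen-4-one F2. Iodination of this fully O-alkylated flavone with I2/CF3CO2Ag in CH2Cl2 at rt takes place at C8 (attack at C6 needs a free 5-OH), which comes back to the route at 8.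

- Step 6 (hindered tri-ortho biaryl coupling; protodeboronation of 10 or hydrodeiodination of 8). The fallback replaces the boron nucleophile by tin and sets out from 9. Stannylation of 9 with Me3SnSnMe3 and Pd(PPh3)4 in toluene at 110 °C gives 3,4-dimethoxy-5-(trimethylstannyl)benzaldehyde F3. Stille coupling of this stannane with 8 (Pd(PPh3)4, CuI, DMF, 80 °C) comes back to the route at 11.

- Step 7 (hydroxide may open the pyranone of the flavone already present, or the hindered condensation may stall). The fallback replaces the aldol by an intermolecular Claisen condensation under non-nucleophilic base and sets out from 11.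
  - Pinnick oxidation (NaClO2, NaH2PO4, 2-methyl-2-butene, t-BuOH/THF/H2O) gives 3-{5,7-bis(benzyloxy)-2-[4-(benzyloxy)phenyl]-4-oxo-4H-chromen-8-yl}-4,5-dimethoxybenzoic acid F4.
  - (COCl)2 with cat. DMF in CH2Cl2 gives 3-{5,7-bis(benzyloxy)-2-[4-(benzyloxy)phenyl]-4-oxo-4H-chromen-8-yl}-4,5-dimethoxybenzoyl chloride F5.
  - Adding this chloride to the dilithio derivative of 2 (LiN(SiMe3)2, 3.5 equiv, THF, −78 to −10 °C) gives 1-[2,4-bis(benzyloxy)-6-hydroxyphenyl]-3-(3-{5,7-bis(benzyloxy)-2-[4-(benzyloxy)phenyl]-4-oxo-4H-chromen-8-yl}-4,5-dimethoxyphenyl)propane-1,3-dione F6.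
  - Acid-catalysed cyclodehydration (TsOH, toluene, 80 °C) comes back to the route at 15, bypassing 13.

## Further compounds

F1 | step 2 | (E)-1-[2,4-bis(benzyloxy)-6-hydroxyphenyl]-3-[4-(benzyloxy)phenyl]prop-2-en-1-one | O=C(/C=C/c1ccc(OCc2ccccc2)cc1)c1c(O)cc(OCc2ccccc2)cc1OCc1ccccc1
F2 | step 2 | 5,7-bis(benzyloxy)-2-[4-(benzyloxy)phenyl]-4H-chromen-4-one | O=c1cc(-c2ccc(OCc3ccccc3)cc2)oc2cc(OCc3ccccc3)cc(OCc3ccccc3)c12
F3 | step 6 | 3,4-dimethoxy-5-(trimethylstannyl)benzaldehyde | COc1cc(C=O)cc([Sn](C)(C)C)c1OC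
F4 | step 7 | 3-{5,7-bis(benzyloxy)-2-[4-(benzyloxy)phenyl]-4-oxo-4H-chromen-8-yl}-4,5-dimethoxybenzoic acid | COc1cc(C(=O)O)cc(-c2c(OCc3ccccc3)cc(OCc3ccccc3)c3c(=O)cc(-c4ccc(OCc5ccccc5)cc4)oc23)c1OC
F5 | step 7 | 3-{5,7-bis(benzyloxy)-2-[4-(benzyloxy)phenyl]-4-oxo-4H-chromen-8-yl}-4,5-dimethoxybenzoyl chloride | COc1cc(C(=O)Cl)cc(-c2c(OCc3ccccc3)cc(OCc3ccccc3)c3c(=O)cc(-c4ccc(OCc5ccccc5)cc4)oc23)c1OC
F6 | step 7 | 1-[2,4-bis(benzyloxy)-6-hydroxyphenyl]-3-(3-{5,7-bis(benzyloxy)-2-[4-(benzyloxy)phenyl]-4-oxo-4H-chromen-8-yl}-4,5-dimethoxyphenyl)propane-1,3-dione | COc1cc(C(=O)CC(=O)c2c(O)cc(OCc3ccccc3)cc2OCc2ccccc2)cc(-c2c(OCc3ccccc3)cc(OCc3ccccc3)c3c(=O)cc(-c4ccc(OCc5ccccc5)cc4)oc23)c1OC
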